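## Analysis of the target

The target is a biflavonoid. A flavone (5-OH, 7-OMe, 4-methoxyphenyl at C2) is joined through its C8 to C3' of ring B of a 5-hydroxy-7-methoxyflavanone, and that ring B carries a free 4'-OH. The only stereocentre is C2 of the flavanone, which is S (read from the SMILES: O1 > aryl > CH2 > H). It is benzylic, bonded to the ring oxygen and β to the ketone, so base can racemise it through retro-oxa-Michael opening to the 2'-hydroxychalcone. It is therefore set late and kept under neutral or acidic conditions afterwards. The C8–C3' axis has three ortho substituents (OMe at C7, the ring oxygen at C8a, OH at C4') and one ortho hydrogen, and is treated as freely rotating. The sensitive groups are two chelated peri-phenols, one free phenol and three methyl ethers that must survive deprotection. The difficulty lies in the hindered biaryl bond between two electron-rich rings, and in a phloroglucinol ring whose three oxygens are all different with the aryl group at C8 rather than C6. The strategy rests on the flavone benzo ring (C4a, C5, C6, C7, C8, C8a). The oxygen at C8a can come from a ketene carbonyl, the methoxy at C7 from an ynol ether and the oxygen at C5 from a vinylogous ester, and the aryl substituent of the alkyne then lands at C8 between C8a and C7.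

## Retrosynthetic reasoning

**28 to 27.** The three phenols of target 28 are exposed last. Two are carried as benzyl ethers in 27 (flavone C5 and ring B C4'), so that one neutral hydrogenolysis frees them without touching the methyl ethers or the C2 stereocentre. The flavanone 5-OH is already free in 27.

**27 to 22 and 26.** The bond from flavanone C2 to ring B C1' is cut. This is the only bond to the stereocentre whose formation can be put under catalyst control in a convergent step, namely an asymmetric conjugate arylation of chromone 26 by boronic acid 22. Cutting O1–C2 instead would require an asymmetric oxa-Michael closure of a chalcone, which is harder to control. The forward reaction must arylate C2 of 26 on one face and leave the far less electrophilic flavone inside 22 alone.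

**22 to 21 to 20.** The boron at C1' is traced back through pinacol boronate 21 to the bromine of flavone 20. That bromine is carried unchanged from starting material 3, so the future C1' is marked from the outset.

**26 to 24 to 23.** The ring A chromone 26 needs one extra carbon between the acetyl methyl and an ortho phenol of 24. Ketone 24 comes from 23 by methylating its one non-chelated hydroxyl. The two ortho hydroxyls of 24 are equivalent, so ring closure has no regiochemical issue.

**20 to 18 to 17 to 14 and 15, and 14 to 13.** The pyranone ring is taken apart at O1–C2 (6-endo closure of ynone 18), at C3–C4 (addition of acetylide 16, from alkyne 15, to aldehyde 14) and at C4–C4a (ortho-formylation of phenol 13). This order is used because 13 has a single free position ortho to its hydroxyl, so C4 can only be attached at C4a.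

**13 to 2 and 8 (key disconnection).** The benzo ring is cut at C8–C8a and C6–C7. This gives cyclobutenone 2 (source of C8a, C4a, C5, C6 and the oxygens at C8a and C5) and aryl ynol ether 8 (source of C7, C8, the methoxy group and ring B). The three oxygens arrive already differentiated as free OH, OMe and OBn. The hindered biaryl bond is never made by cross-coupling, because it enters as the unhindered aryl–alkyne bond of 8.

**8 to 4 and 7, 4 to 3, 7 to 6 to 5, 2 to 1.** The aryl–alkyne bond of 8 comes from a coupling of iodide 4 at its C–I bond with zinc acetylide 7. Reagent 7 is made in the flask from lithium acetylide 6, and 6 from chloroacetal 5. Iodide 4 is the benzyl ether of phenol 3. Cyclobutenone 2 is obtained from commercial 1 by exchange of its alkoxy group.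

## Alternatives that were turned down

**Alternative 1:** The pyranone is cut at C4–C4a. In the forward step the acrylic acid A1 is dissolved in Eaton's reagent (P2O5 in MeSO3H); the acylium ion attacks the only free position ortho to the aryloxy oxygen and gives flavone A2.
- For: the acylation is classical, and its regiochemistry is unambiguous. It reaches a flavone from a biaryl phenol in about two operations, against four in the chosen route, so it is stronger on that point.
- Against: the tri-ortho-substituted biaryl is left unsolved and would need a hindered cross-coupling that spares an aryl bromide. A2 carries identical methyl ethers at C5 and C7, so a chelation-controlled demethylation must later find one methyl ether among four. The isopropyl ether sits in strong acid.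
- Comparison: the chosen strategy is longer after the biaryl stage, but it delivers the three oxygens differentiated and makes the biaryl without a hindered coupling.

**Alternative 2:** The flavanone is cut at C2–C3. The diazoketone A3 is decomposed by the chiral divalent rhodium carboxylate Rh2(PTTL)4 (the enantiomer selected for 2S), and the carbenoid inserts into a benzylic ether C–H to give A4.
- For: ring C and the stereocentre are made in one late catalytic step, with no boron chemistry and no separate chromone. On convergence at the stereocentre it is the more direct plan.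
- Against: an acceptor-only carbenoid is unselective. The ether oxygen is placed to form a five-membered oxonium ylide, whose benzyl shift gives a benzofuranone. Six-membered insertion is less favoured than five-membered, and the enantiocontrol is hard to predict. A3 must also be assembled on the complete flavone–biaryl, so the riskiest step falls on the most valuable intermediate.
- Comparison: the chosen route sets C2 by a conjugate arylation with a well-understood facial model and places its main risk early on small fragments. It still needs the biaryl solution that alternative 2 leaves open.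

**Alternative 3:** Ring B is cut at C2'–C3' and C1'–C6'. The siloxydiene A5 adds propynal A6 and the adduct is dehydrogenated with DDQ to give aldehyde A7.
- For: like the chosen route, it avoids a hindered biaryl coupling. The 2-siloxy group directs the "para" orientation, and the aldehyde is a convenient handle for chalcone chemistry.
- Against: A5 requires a flavone already functionalised at C8, so the C8 versus C6 problem is only moved. The leading bond of the cycloaddition forms at the diene terminus next to the di-ortho-substituted flavonyl group. From A7 the stereocentre would have to come from an asymmetric chalcone cyclisation, a weaker method than catalytic arylation.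
- Comparison: equal on the biaryl; the chosen route is better on oxygen differentiation and on C2, and alternative 3 offers a more classical flavone core.

Key step: step 4

Remark: the (R) ligand in step 13 is specified by analogy, on the basis that the (S) ligand places aryl groups on the face of cyclic enones and chromones that corresponds to (2R); the sense is to be confirmed on a model chromone first. Compounds 10 and 17 are racemic at centres that are lost later.

## Route

**Step 1**
Reactants: 1 3-ethoxycyclobut-2-en-1-one
Product: 2 3-(benzyloxy)cyclobut-2-en-1-one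
Conditions: BnOH (3 equiv), CSA (5 mol%), toluene, 30 °C, 40 mbar (EtOH removed); Et3N quench
Reagents that add atoms: benzyl alcohol, OCc1ccccc1
Why: Acid-catalysed transetherification of a vinylogous ester by addition–elimination through the O-protonated cyclobutenone, the exchange that squarate esters also undergo; removal of ethanol drives it and the temperature stays far below that of electrocyclic opening.

**Step 2**
Reactants: 3 4-bromo-2-iodophenol
Product: 4 1-(benzyloxy)-4-bromo-2-iodobenzene
Conditions: BnBr (1.1 equiv), K2CO3 (1.5 equiv), DMF, rt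
Reagents that add atoms: benzyl bromide, BrCc1ccccc1
Why: Williamson etherification of the phenoxide; both halides are inert.

**Step 3**
Reactants: 5 chloroacetaldehyde dimethyl acetal (2-chloro-1,1-dimethoxyethane); 4 1-(benzyloxy)-4-bromo-2-iodobenzene
Product: 8 1-(benzyloxy)-4-bromo-2-(methoxyethynyl)benzene, via lithium methoxyacetylide 6 (not isolated), via methoxyethynylzinc chloride 7 (not isolated)
Conditions: 5 (1.6 equiv), LiNEt2 (4.8 equiv, from n-BuLi and Et2NH), THF, −78 → 0 °C; ZnCl2 (1.7 equiv), 0 °C; then 4 (1.0 equiv), Pd(PPh3)4 (5 mol%), THF, rt; purification on Et3N-deactivated silica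
Reagents that add atoms: none
Why: Double elimination (methanol, then HCl) and deprotonation of the chloroacetal give the alkoxyacetylide, which is transmetalated to zinc for a Negishi coupling. Zerovalent palladium inserts into C–I much faster than into C–Br at room temperature, so the bromide is kept.

**Step 4**
Reactants: 2 3-(benzyloxy)cyclobut-2-en-1-one; 8 1-(benzyloxy)-4-bromo-2-(methoxyethynyl)benzene
Product: 13 4,2'-bis(benzyloxy)-5'-bromo-6-methoxy-[1,1'-biphenyl]-2-ol, via vinylketene 9 (not isolated), via vinylcyclobutenone 10 (not isolated), via dienylketene 11 (not isolated), via cyclohexadienone 12 (not isolated)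
Conditions: 2 (1.3 equiv), 8 (1.0 equiv), toluene (0.3 M), 80 → 110 °C, sealed tube; then KOH, MeOH/THF, rt
Reagents that add atoms: none
Why: This is the Danheiser benzannulation of a cyclobutenone with an alkoxyalkyne, here run with a 3-alkoxycyclobutenone partner. Thermal conrotatory 4π opening of 2 gives vinylketene 9, whose ketene C=C adds alkyne 8 in a [2+2] step to give 10, making the future C8–C8a and C6–C7 bonds. Reversible 4π opening of 10 gives dienylketene 11, and only the isomer with the ketene carbon and the benzyloxyvinyl group cis goes forward. The six-membered ring is closed by a thermal disrotatory 6π electrocyclisation of 11 (the nucleophilic enol ether terminus bonding to the ketene carbon) to cyclohexadienone 12, and tautomerisation to the phenol makes the cascade irreversible. No stereocentre is created, since the sp3 centre of 10 is lost on ring opening. The selectivity needed is the orientation of the [2+2] step: the methoxy oxygen polarises the alkyne so that the aryl-bearing carbon is nucleophilic and bonds to the ketene carbonyl carbon, which puts ring B between the phenol and the methoxy group. The methyl ynol ether has no β-hydrogen and so cannot lose an alkene by a retro-ene path at this temperature, and the bromide and both benzyl ethers are inert to heat alone. The basic methanolysis at the end returns any phenol that was O-acylated by excess ketene.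

**Step 5**
Reactants: 13 4,2'-bis(benzyloxy)-5'-bromo-6-methoxy-[1,1'-biphenyl]-2-ol
Product: 14 4,2'-bis(benzyloxy)-5'-bromo-2-hydroxy-6-methoxy-[1,1'-biphenyl]-3-carbaldehyde
Conditions: MgCl2 (2 equiv), Et3N (4 equiv), (CH2O)n (6 equiv), MeCN, 80 °C; dilute HCl work-up
Reagents that add atoms: formaldehyde (as paraformaldehyde), C=O
Why: Casnati–Skattebøl ortho-formylation: the magnesium phenoxide delivers formaldehyde to the only free ortho carbon and a second formaldehyde oxidises the hydroxymethyl intermediate by hydride transfer. The position between the two ethers is not reached by this chelated pathway.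

**Step 6**
Reactants: 15 1-ethynyl-4-methoxybenzene; 14 4,2'-bis(benzyloxy)-5'-bromo-2-hydroxy-6-methoxy-[1,1'-biphenyl]-3-carbaldehyde
Product: 17 1-[4,2'-bis(benzyloxy)-5'-bromo-2-hydroxy-6-methoxy-[1,1'-biphenyl]-3-yl]-3-(4-methoxyphenyl)prop-2-yn-1-ol (racemic), via lithium (4-methoxyphenyl)acetylide 16 (not isolated)
Conditions: 15 (3.3 equiv), n-BuLi (3.1 equiv), THF, −78 °C; then 14, −78 → 0 °C; aq. NH4Cl
Reagents that add atoms: none
Why: 1,2-Addition of a lithium acetylide to the aldehyde, with the first equivalent consumed by the phenol. Acetylides do not exchange with the aryl bromide, and the racemic carbinol centre is removed in step 7.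

**Step 7**
Reactants: 17 1-[4,2'-bis(benzyloxy)-5'-bromo-2-hydroxy-6-methoxy-[1,1'-biphenyl]-3-yl]-3-(4-methoxyphenyl)prop-2-yn-1-ol
Product: 18 1-[4,2'-bis(benzyloxy)-5'-bromo-2-hydroxy-6-methoxy-[1,1'-biphenyl]-3-yl]-3-(4-methoxyphenyl)prop-2-yn-1-one
Conditions: activated MnO2 (15 equiv), CH2Cl2, rt
Reagents that add atoms: none
Why: Selective oxidation of a benzylic, propargylic alcohol by MnO2; the phenol, ethers and bromide are not affected.

**Step 8**
Reactants: 18 1-[4,2'-bis(benzyloxy)-5'-bromo-2-hydroxy-6-methoxy-[1,1'-biphenyl]-3-yl]-3-(4-methoxyphenyl)prop-2-yn-1-one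
Product: 20 5-(benzyloxy)-8-[2-(benzyloxy)-5-bromophenyl]-7-methoxy-2-(4-methoxyphenyl)-4H-chromen-4-one, via diethylaminoenone 19 (not isolated)
Conditions: Et2NH (5 equiv), EtOH/THF (1:1), rt → 60 °C
Reagents that add atoms: none
Why: Conjugate addition of the amine to the ynone gives β-aminoenone 19, and the phenol then replaces the amine at the same carbon by addition–elimination. This forces the 6-endo O1–C2 closure to the flavone and excludes the 5-exo closure to an aurone.

**Step 9**
Reactants: 20 5-(benzyloxy)-8-[2-(benzyloxy)-5-bromophenyl]-7-methoxy-2-(4-methoxyphenyl)-4H-chromen-4-one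
Product: 21 5-(benzyloxy)-8-[2-(benzyloxy)-5-(4,4,5,5-tetramethyl-1,3,2-dioxaborolan-2-yl)phenyl]-7-methoxy-2-(4-methoxyphenyl)-4H-chromen-4-one
Conditions: B2pin2 (1.3 equiv), Pd(dppf)Cl2·CH2Cl2 (5 mol%), KOAc (3 equiv), 1,4-dioxane, 90 °C
Reagents that add atoms: bis(pinacolato)diboron, CC1(C)OB(OC1(C)C)B1OC(C)(C)C(C)(C)O1
Why: Miyaura borylation of an unhindered aryl bromide; the weak acetate base suppresses Suzuki coupling of the product, and the flavone and benzyl ethers are inert.

**Step 10**
Reactants: 21 5-(benzyloxy)-8-[2-(benzyloxy)-5-(4,4,5,5-tetramethyl-1,3,2-dioxaborolan-2-yl)phenyl]-7-methoxy-2-(4-methoxyphenyl)-4H-chromen-4-one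
Product: 22 {4-(benzyloxy)-3-[5-(benzyloxy)-7-methoxy-2-(4-methoxyphenyl)-4-oxo-4H-chromen-8-yl]phenyl}boronic acid
Conditions: NaIO4 (3 equiv), NH4OAc (3 equiv), acetone/H2O (1:1), rt
Reagents that add atoms: water, O
Why: Periodate cleaves the pinacol released in the hydrolysis equilibrium, which frees the boronic acid under near-neutral conditions. No free phenol is present to be oxidised.

**Step 11**
Reactants: 23 2,4,6-trihydroxyacetophenone
Product: 24 1-(2,6-dihydroxy-4-methoxyphenyl)ethan-1-one
Conditions: Me2SO4 (1.0 equiv), K2CO3 (1.0 equiv), acetone, rt → 40 °C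
Reagents that add atoms: dimethyl sulfate, COS(=O)(=O)OC
Why: The 4-hydroxyl is the only one not hydrogen-bonded to the acetyl carbonyl and is the most acidic, so one equivalent of alkylating agent methylates it selectively.

**Step 12**
Reactants: 24 1-(2,6-dihydroxy-4-methoxyphenyl)ethan-1-one
Product: 26 5-hydroxy-7-methoxy-4H-chromen-4-one, via dimethylaminoenone 25 (not isolated)
Conditions: Me2NCH(OMe)2 (2.2 equiv), toluene, 80 °C; then AcOH, 100 °C
Reagents that add atoms: N,N-dimethylformamide dimethyl acetal, COC(OC)N(C)C
Why: Condensation at the acetyl methyl gives enaminone 25, and acid-promoted addition–elimination by an ortho phenol closes the pyranone with loss of dimethylamine. The two ortho hydroxyls are equivalent, so only one chromone can form.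

**Step 13**
Reactants: 22 {4-(benzyloxy)-3-[5-(benzyloxy)-7-methoxy-2-(4-methoxyphenyl)-4-oxo-4H-chromen-8-yl]phenyl}boronic acid; 26 5-hydroxy-7-methoxy-4H-chromen-4-one
Product: 27 (2S)-2-{4-(benzyloxy)-3-[5-(benzyloxy)-7-methoxy-2-(4-methoxyphenyl)-4-oxo-4H-chromen-8-yl]phenyl}-5-hydroxy-7-methoxy-2,3-dihydro-4H-chromen-4-one
Conditions: 22 (1.0 equiv), 26 (1.5 equiv), Pd(OCOCF3)2 (7.5 mol%), (R)-t-BuPyOx (9 mol%), NH4PF6 (30 mol%), H2O (5 equiv), ClCH2CH2Cl, 60 °C
Reagents that add atoms: none
Why: Asymmetric conjugate addition of an arylboronic acid to a chromone under cationic divalent palladium–pyridine-oxazoline catalysis: transmetalation, enantio-determining insertion of C2=C3 into the aryl–palladium bond, then protonolysis of the palladium enolate. The tert-butyl group of the (R) ligand shields one face of the bound chromone, so the aryl group is delivered to the face that gives (2S). The chelated 5-OH makes 26 more electrophilic, while the 2-aryl flavone inside 22 is β,β-disubstituted and electron-rich and is not arylated.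

**Step 14**
Reactants: 27 (2S)-2-{4-(benzyloxy)-3-[5-(benzyloxy)-7-methoxy-2-(4-methoxyphenyl)-4-oxo-4H-chromen-8-yl]phenyl}-5-hydroxy-7-methoxy-2,3-dihydro-4H-chromen-4-one
Product: 28 (2S)-5-hydroxy-2-{4-hydroxy-3-[5-hydroxy-7-methoxy-2-(4-methoxyphenyl)-4-oxo-4H-chromen-8-yl]phenyl}-7-methoxy-2,3-dihydro-4H-chromen-4-one
Conditions: H2 (1 atm), 10% Pd/C, EtOAc/THF, rt, stopped after uptake of 2 equiv
Reagents that add atoms: none
Why: Hydrogenolysis of two aryl benzyl ethers under neutral conditions, so C2 cannot epimerise by ring opening. The methyl ethers, the flavone C2=C3 bond and the benzylic C2–O1 bond react much more slowly.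

## Compound list

1 | 3-ethoxycyclobut-2-en-1-one | CCOC1=CC(=O)C1 | starting material
2 | 3-(benzyloxy)cyclobut-2-en-1-one | O=C1C=C(OCc2ccccc2)C1 | intermediate
3 | 4-bromo-2-iodophenol | Oc1ccc(Br)cc1I | starting material
4 | 1-(benzyloxy)-4-bromo-2-iodobenzene | Brc1ccc(OCc2ccccc2)c(I)c1 | intermediate
5 | chloroacetaldehyde dimethyl acetal | COC(CCl)OC | starting material
6 | lithium methoxyacetylide | [Li]C#COC | intermediate (not isolated)
7 | methoxyethynylzinc chloride | COC#C[Zn]Cl | intermediate (not isolated)
8 | 1-(benzyloxy)-4-bromo-2-(methoxyethynyl)benzene | COC#Cc1cc(Br)ccc1OCc1ccccc1 | intermediate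
9 | 3-(benzyloxy)buta-1,3-dien-1-one (vinylketene) | C=C(OCc1ccccc1)C=C=O | intermediate (not isolated)
10 | 4-[1-(benzyloxy)ethenyl]-2-[2-(benzyloxy)-5-bromophenyl]-3-methoxycyclobut-2-en-1-one (racemic) | COC1=C(c2cc(Br)ccc2OCc2ccccc2)C(=O)C1C(=C)OCc1ccccc1 | intermediate (not isolated)
11 | (3E)-5-(benzyloxy)-2-[2-(benzyloxy)-5-bromophenyl]-3-methoxyhexa-1,3,5-trien-1-one (dienylketene) | O=C=C(c1cc(Br)ccc1OCc1ccccc1)/C(OC)=C\C(=C)OCc1ccccc1 | intermediate (not isolated)
12 | 5-(benzyloxy)-2-[2-(benzyloxy)-5-bromophenyl]-3-methoxycyclohexa-2,4-dien-1-one | COC1=C(c2cc(Br)ccc2OCc2ccccc2)C(=O)CC(OCc2ccccc2)=C1 | intermediate (not isolated)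
13 | 4,2'-bis(benzyloxy)-5'-bromo-6-methoxy-[1,1'-biphenyl]-2-ol | COc1cc(OCc2ccccc2)cc(O)c1-c1cc(Br)ccc1OCc1ccccc1 | intermediate
14 | 4,2'-bis(benzyloxy)-5'-bromo-2-hydroxy-6-methoxy-[1,1'-biphenyl]-3-carbaldehyde | COc1cc(OCc2ccccc2)c(C=O)c(O)c1-c1cc(Br)ccc1OCc1ccccc1 | intermediate
15 | 1-ethynyl-4-methoxybenzene | C#Cc1ccc(OC)cc1 | starting material
16 | lithium (4-methoxyphenyl)acetylide | [Li]C#Cc1ccc(OC)cc1 | intermediate (not isolated)
17 | 1-[4,2'-bis(benzyloxy)-5'-bromo-2-hydroxy-6-methoxy-[1,1'-biphenyl]-3-yl]-3-(4-methoxyphenyl)prop-2-yn-1-ol (racemic) | COc1ccc(C#CC(O)c2c(OCc3ccccc3)cc(OC)c(-c3cc(Br)ccc3OCc3ccccc3)c2O)cc1 | intermediate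
18 | 1-[4,2'-bis(benzyloxy)-5'-bromo-2-hydroxy-6-methoxy-[1,1'-biphenyl]-3-yl]-3-(4-methoxyphenyl)prop-2-yn-1-one | COc1ccc(C#CC(=O)c2c(OCc3ccccc3)cc(OC)c(-c3cc(Br)ccc3OCc3ccccc3)c2O)cc1 | intermediate
19 | (2E)-1-[4,2'-bis(benzyloxy)-5'-bromo-2-hydroxy-6-methoxy-[1,1'-biphenyl]-3-yl]-3-(diethylamino)-3-(4-methoxyphenyl)prop-2-en-1-one | CCN(CC)/C(=C/C(=O)c1c(OCc2ccccc2)cc(OC)c(-c2cc(Br)ccc2OCc2ccccc2)c1O)c1ccc(OC)cc1 | intermediate (not isolated)
20 | 5-(benzyloxy)-8-[2-(benzyloxy)-5-bromophenyl]-7-methoxy-2-(4-methoxyphenyl)-4H-chromen-4-one | COc1ccc(-c2cc(=O)c3c(OCc4ccccc4)cc(OC)c(-c4cc(Br)ccc4OCc4ccccc4)c3o2)cc1 | intermediate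
21 | 5-(benzyloxy)-8-[2-(benzyloxy)-5-(4,4,5,5-tetramethyl-1,3,2-dioxaborolan-2-yl)phenyl]-7-methoxy-2-(4-methoxyphenyl)-4H-chromen-4-one | COc1ccc(-c2cc(=O)c3c(OCc4ccccc4)cc(OC)c(-c4cc(B5OC(C)(C)C(C)(C)O5)ccc4OCc4ccccc4)c3o2)cc1 | intermediate
22 | {4-(benzyloxy)-3-[5-(benzyloxy)-7-methoxy-2-(4-methoxyphenyl)-4-oxo-4H-chromen-8-yl]phenyl}boronic acid | COc1ccc(-c2cc(=O)c3c(OCc4ccccc4)cc(OC)c(-c4cc(B(O)O)ccc4OCc4ccccc4)c3o2)cc1 | intermediate
23 | 2,4,6-trihydroxyacetophenone | CC(=O)c1c(O)cc(O)cc1O | starting material
24 | 1-(2,6-dihydroxy-4-methoxyphenyl)ethan-1-one | CC(=O)c1c(O)cc(OC)cc1O | intermediate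
25 | (2E)-1-(2,6-dihydroxy-4-methoxyphenyl)-3-(dimethylamino)prop-2-en-1-one | CN(C)/C=C/C(=O)c1c(O)cc(OC)cc1O | intermediate (not isolated)
26 | 5-hydroxy-7-methoxy-4H-chromen-4-one | COc1cc(O)c2c(=O)ccoc2c1 | intermediate
27 | (2S)-2-{4-(benzyloxy)-3-[5-(benzyloxy)-7-methoxy-2-(4-methoxyphenyl)-4-oxo-4H-chromen-8-yl]phenyl}-5-hydroxy-7-methoxy-2,3-dihydro-4H-chromen-4-one | COc1ccc(-c2cc(=O)c3c(OCc4ccccc4)cc(OC)c(-c4cc([C@@H]5CC(=O)c6c(O)cc(OC)cc6O5)ccc4OCc4ccccc4)c3o2)cc1 | intermediate
28 | (2S)-5-hydroxy-2-{4-hydroxy-3-[5-hydroxy-7-methoxy-2-(4-methoxyphenyl)-4-oxo-4H-chromen-8-yl]phenyl}-7-methoxy-2,3-dihydro-4H-chromen-4-one | COc1ccc(-c2cc(=O)c3c(O)cc(OC)c(-c4cc([C@@H]5CC(=O)c6c(O)cc(OC)cc6O5)ccc4O)c3o2)cc1 | target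

## Step count and least certain steps

Total: 14 steps. Longest linear sequence: 11 steps (2, 3, 4, 5, 6, 7, 8, 9, 10, 13, 14, from 4-bromo-2-iodophenol).

**Step 4 (key step).** The vinylogous-ester stabilisation of 2 may push the ring opening to temperatures at which the alkoxyvinylketene oligomerises or the ynol ether degrades before the [2+2] capture. Aryl conjugation could also erode the regiocontrol exerted by the methoxy group.
Fallback: it sets out from alkyne 8 and makes the same vinylketene 9 without a cyclobutenone. Benzyl alcohol is added to commercial ethyl but-2-ynoate under PMe3 catalysis to give ethyl (2E)-3-(benzyloxy)but-2-enoate F1. Saponification with LiOH gives (2E)-3-(benzyloxy)but-2-enoic acid F2, and (COCl)2 gives (2E)-3-(benzyloxy)but-2-enoyl chloride F3. Slow addition of F3 to 8 and Et3N in toluene at 0 °C generates 9 by 1,4-dehydrochlorination. It is trapped as 10, and warming to 80–110 °C carries 10 through 11 and 12 to 13, where the route is rejoined.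

**Step 1.** Alcohol addition at the carbonyl with ring cleavage to acetoacetate-type products, or acid-induced polymerisation, may compete with the exchange.
Fallback: it sets out from 1. Hydrolysis with cold dilute HCl gives cyclobutane-1,3-dione F4, whose acidic enol is O-benzylated with BnBr and Ag2O in CH2Cl2 to return to 2.

**Step 3.** Incomplete double elimination of the chloroacetal, homocoupling of the zinc acetylide, or hydration of the ynol ether during isolation may lower the supply of 8.
Fallback: it sets out from 4. Selective iodine–magnesium exchange (i-PrMgCl·LiCl, THF, −20 °C) and acylation with N,2-dimethoxy-N-methylacetamide give 1-[2-(benzyloxy)-5-bromophenyl]-2-methoxyethan-1-one F5. KHMDS and PhNTf2 convert it into (1Z)-1-[2-(benzyloxy)-5-bromophenyl]-2-methoxyethenyl trifluoromethanesulfonate F6. Elimination of triflate with KOt-Bu in THF at −78 °C gives 8.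

**Step 13.** The 5-hydroxy-4-oxo unit of 26 may chelate and sequester the cationic palladium, protodeboronation of the electron-rich boronic acid may outrun insertion, or the facial selectivity may be insufficient.
Fallback: it sets out from 22 and 26. Benzylation of 26 (BnBr, K2CO3, DMF) gives 5-(benzyloxy)-7-methoxy-4H-chromen-4-one F7. A Hayashi–Miyaura addition of 22 under monovalent rhodium catalysis ([RhCl(C2H4)2]2, the appropriate enantiomer of 2,5-diphenylbicyclo[2.2.2]octa-2,5-diene, substoichiometric aqueous K3PO4, dioxane, 30 °C) gives (2S)-5-(benzyloxy)-2-{4-(benzyloxy)-3-[5-(benzyloxy)-7-methoxy-2-(4-methoxyphenyl)-4-oxo-4H-chromen-8-yl]phenyl}-7-methoxy-2,3-dihydro-4H-chromen-4-one F8. Hydrogenolysis under the conditions of step 14 removes all three benzyl groups and rejoins the route at 28.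

**Step 14.** Over-reduction may occur, either saturation of the flavone C2=C3 bond or reductive opening of the benzylic C2–O1 bond of the flavanone.
Fallback: it sets out from 27 and reaches 28 directly by non-reductive debenzylation with BCl3 and pentamethylbenzene as cation scavenger in CH2Cl2 at −78 °C, which leaves aryl methyl ethers intact at that temperature.

## Further compounds

F1 | step 4 | ethyl (2E)-3-(benzyloxy)but-2-enoate | CCOC(=O)/C=C(\C)OCc1ccccc1
F2 | step 4 | (2E)-3-(benzyloxy)but-2-enoic acid | OC(=O)/C=C(\C)OCc1ccccc1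
F3 | step 4 | (2E)-3-(benzyloxy)but-2-enoyl chloride | ClC(=O)/C=C(\C)OCc1ccccc1
F4 | step 1 | cyclobutane-1,3-dione | O=C1CC(=O)C1
F5 | step 3 | 1-[2-(benzyloxy)-5-bromophenyl]-2-methoxyethan-1-one | COCC(=O)c1cc(Br)ccc1OCc1ccccc1
F6 | step 3 | (1Z)-1-[2-(benzyloxy)-5-bromophenyl]-2-methoxyethenyl trifluoromethanesulfonate | CO/C=C(\OS(=O)(=O)C(F)(F)F)c1cc(Br)ccc1OCc1ccccc1
F7 | step 13 | 5-(benzyloxy)-7-methoxy-4H-chromen-4-one | COc1cc(OCc2ccccc2)c2c(=O)ccoc2c1
F8 | step 13 | (2S)-5-(benzyloxy)-2-{4-(benzyloxy)-3-[5-(benzyloxy)-7-methoxy-2-(4-methoxyphenyl)-4-oxo-4H-chromen-8-yl]phenyl}-7-methoxy-2,3-dihydro-4H-chromen-4-one | COc1ccc(-c2cc(=O)c3c(OCc4ccccc4)cc(OC)c(-c4cc([C@@H]5CC(=O)c6c(OCc7ccccc7)cc(OC)cc6O5)ccc4OCc4ccccc4)c3o2)cc1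
F0 | step 14 | none | none
A1 | alternative 1 | (2Z)-3-{[5'-bromo-4,6-dimethoxy-2'-(propan-2-yloxy)-[1,1'-biphenyl]-2-yl]oxy}-3-(4-methoxyphenyl)prop-2-enoic acid | OC(=O)/C=C(\Oc1cc(OC)cc(OC)c1-c1cc(Br)ccc1OC(C)C)c1ccc(OC)cc1
A2 | alternative 1 | 8-[5-bromo-2-(propan-2-yloxy)phenyl]-5,7-dimethoxy-2-(4-methoxyphenyl)-4H-chromen-4-one | COc1ccc(-c2cc(=O)c3c(OC)cc(OC)c(-c4cc(Br)ccc4OC(C)C)c3o2)cc1
A3 | alternative 2 | 1-{2-({4-(benzyloxy)-3-[5-(benzyloxy)-7-methoxy-2-(4-methoxyphenyl)-4-oxo-4H-chromen-8-yl]phenyl}methoxy)-6-[(tert-butyldimethylsilyl)oxy]-4-methoxyphenyl}-2-diazoethan-1-one | COc1ccc(-c2cc(=O)c3c(OCc4ccccc4)cc(OC)c(-c4cc(COc5cc(OC)cc(O[Si](C)(C)C(C)(C)C)c5C(=O)C=[N+]=[N-])ccc4OCc4ccccc4)c3o2)cc1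
A4 | alternative 2 | (2S)-2-{4-(benzyloxy)-3-[5-(benzyloxy)-7-methoxy-2-(4-methoxyphenyl)-4-oxo-4H-chromen-8-yl]phenyl}-5-[(tert-butyldimethylsilyl)oxy]-7-methoxy-2,3-dihydro-4H-chromen-4-one | COc1ccc(-c2cc(=O)c3c(OCc4ccccc4)cc(OC)c(-c4cc([C@@H]5CC(=O)c6c(O[Si](C)(C)C(C)(C)C)cc(OC)cc6O5)ccc4OCc4ccccc4)c3o2)cc1
A5 | alternative 3 | 5-(benzyloxy)-8-{(1Z)-2-[(tert-butyldimethylsilyl)oxy]buta-1,3-dien-1-yl}-7-methoxy-2-(4-methoxyphenyl)-4H-chromen-4-one | COc1ccc(-c2cc(=O)c3c(OCc4ccccc4)cc(OC)c(/C=C(\O[Si](C)(C)C(C)(C)C)C=C)c3o2)cc1
A6 | alternative 3 | propynal | C#CC=O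
A7 | alternative 3 | 3-[5-(benzyloxy)-7-methoxy-2-(4-methoxyphenyl)-4-oxo-4H-chromen-8-yl]-4-[(tert-butyldimethylsilyl)oxy]benzaldehyde | COc1ccc(-c2cc(=O)c3c(OCc4ccccc4)cc(OC)c(-c4cc(C=O)ccc4O[Si](C)(C)C(C)(C)C)c3o2)cc1
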